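The target is cut at the two bonds on either side of C4–C5, namely C5–C6 and C3–C4. Carbinol carbon C5 carries on one side C6–C7 and the guaiacyl ring, a fragment that hydroboration of a vinylarene supplies, and on the other side C4, attached to the C3 ketone of the arm that ends in C2–C1 and the catechol ring. An enantioselective nickel-catalysed conjunctive coupling inserts a vinyl unit between the alkylborane and an acid chloride, making both bonds and the C5–B stereocentre in one operation; oxidation then reveals the aldol. Its precursor is a lithium B-vinyl-B-(2-arylethyl)-9-BBN borate with the guaiacyl phenol benzylated.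

Key step: step 5

Remark on numbering: the heptanone chain runs from C1 (CH2 on the catechol ring) through C3 (ketone) and C5 (carbinol) to C7 (CH2 on the guaiacyl ring).

Remark: the sense of induction of the nickel/diamine catalyst with an acyl electrophile cannot be predicted with certainty. The route uses the enantiomer of the diamine for which a pilot run with Mosher ester analysis of the C5 alcohol shows the (5R) series.

Remark: 9-BBN is bought as its dimer or as a THF solution and is drawn as the monomer.

Step 1
Reactants: 1 2-methoxy-4-vinylphenol (4-vinylguaiacol)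
Product: 2 1-benzyloxy-2-methoxy-4-vinylbenzene
Conditions: BnBr (1.1 equiv), K2CO3 (1.5 equiv), DMF, rt, dark, BHT (trace)
Reagents that add atoms: benzyl bromide, BrCc1ccccc1
Why: Williamson ether synthesis in which the phenoxide displaces bromide from the benzylic halide, run at room temperature with a radical inhibitor so that the polymerisation-prone styrene is left intact.

Step 2
Reactants: 3 tetravinylstannane
Product: 4 vinyllithium (halide-free)
Conditions: n-BuLi (4 equiv, hexanes), pentane, rt, Ar; filter the precipitate, wash with pentane; dissolve in cold THF, titrate, use promptly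
Reagents that add atoms: n-butyllithium, CCCC[Li]
Why: Tin–lithium exchange (transmetalation) places lithium on the more electronegative sp2 carbon, and the vinyllithium precipitates from the hydrocarbon while tetrabutylstannane stays dissolved, so the reagent should be obtained free of lithium halide.

Step 3
Reactants: 5 3-(3,4-dihydroxyphenyl)propanoic acid (dihydrocaffeic acid)
Product: 7 3-[3,4-bis(benzyloxy)phenyl]propanoic acid, via benzyl ester 6 (not isolated)
Conditions: BnBr (3.3 equiv), K2CO3 (4 equiv), DMF, 60 °C, N2; crude ester, NaOH (aq), THF/MeOH, 50 °C; HCl to pH 2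
Reagents that add atoms: benzyl bromide, BrCc1ccccc1; sodium hydroxide, [Na+].[OH-]
Why: Exhaustive O-benzylation of both phenols and the carboxylate (Williamson-type alkylation) followed by saponification, in which hydroxide cleaves only the benzyl ester while the aryl benzyl ethers are inert, should deliver the acid without purification of the intermediate.

Step 4
Reactants: 7 3-[3,4-bis(benzyloxy)phenyl]propanoic acid
Product: 8 3-[3,4-bis(benzyloxy)phenyl]propanoyl chloride
Conditions: (COCl)2 (1.3 equiv), DMF (cat.), CH2Cl2, 0 °C to rt; evaporate, strip with toluene; use at once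
Reagents that add atoms: oxalyl chloride, ClC(=O)C(Cl)=O
Why: Acid chloride formation by Vilsmeier-type activation with catalytic DMF releases only gases, so evaporation should leave an electrophile free of reagents that would destroy the borate, and the benzyl ethers are untouched in the absence of a Lewis acid.

Step 5
Reactants: 2 1-benzyloxy-2-methoxy-4-vinylbenzene; 9 9-borabicyclo[3.3.1]nonane (9-BBN); 4 vinyllithium; 8 3-[3,4-bis(benzyloxy)phenyl]propanoyl chloride
Product: 13 (5R)-1-[3,4-bis(benzyloxy)phenyl]-7-(4-benzyloxy-3-methoxyphenyl)-5-hydroxyheptan-3-one, via alkylborane 10 (not isolated), via lithium vinylborate 11 (not isolated), via boryl ketone 12 (not isolated)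
Conditions: 2 (1.05 equiv), 9-BBN (1.0 equiv), THF, 60 °C; vinyllithium (1.0 equiv), −78 to 0 °C; Ni(acac)2 (5 mol %), C2-symmetric N,N'-dimethyl-1,2-diphenylethane-1,2-diamine (6 mol %, premixed, enantiomer chosen for (5R)-13), THF, −20 °C, 8 (1.1 equiv) by syringe pump over 2 h; then pH 7 phosphate buffer, 30% H2O2, 0 °C to rt
Reagents that add atoms: hydrogen peroxide, OO
Why: Proposed new method: after anti-Markovnikov hydroboration of the vinylarene and addition of vinyllithium to boron, zerovalent nickel generated in situ inserts into the C–Cl bond of 8, the divalent acyl nickel chloride binds the vinyl group of the borate, and this π-activation triggers a 1,2-shift of the exocyclic 2-arylethyl group from boron to the boron-bearing vinyl carbon, anti to nickel (C6–C5 bond and C5–B stereocentre), after which acyl–alkyl reductive elimination forms C4–C3. The closest known reaction types are the racemic nickel-catalysed conjunctive coupling of vinyl-9-BBN borates with acid chlorides or anhydrides and the enantioselective nickel/chiral 1,2-diamine conjunctive coupling of the same borates with aryl halides, and the proposal combines the electrophile of the first with the ligand control of the second. No ring is closed. The C5 stereocentre is controlled by the chiral diamine on nickel, which determines the face of the vinyl borate that the metal binds and hence the face on which the anti migration occurs, and the buffered peroxide oxidation then exchanges boron for oxygen with retention to give the (5R) alcohol. The step needs enantiofacial selectivity and needs the catalysed conjunctive path to outpace racemic uncatalysed acylation of the borate and direct alkyl transfer; the bicyclic 9-BBN carbons migrate poorly so only the primary 2-arylethyl group shifts, and slow addition of 8 at low temperature keeps the background small. Benzyl ethers are inert to the borane, to vinyllithium and to low-valent nickel, and oxidation at pH 7 avoids dehydration and retro-aldol cleavage of the β-hydroxy ketone.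

Step 6
Reactants: 13 (5R)-1-[3,4-bis(benzyloxy)phenyl]-7-(4-benzyloxy-3-methoxyphenyl)-5-hydroxyheptan-3-one
Product: 14 (5R)-1-(3,4-dihydroxyphenyl)-5-hydroxy-7-(4-hydroxy-3-methoxyphenyl)heptan-3-one (target CNP0094522.1)
Conditions: H2 (1 atm), Pd/C (10 wt %), EtOAc/EtOH, rt; filter under N2
Reagents that add atoms: none
Why: Catalytic hydrogenolysis cleaves the three benzylic C–O bonds of the aryl benzyl ethers under neutral conditions, whereas the dialkyl ketone, the aryl methyl ether and the non-benzylic C5 carbinol are inert, so the stereocentre should be carried through unchanged.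

Compound list
1 | 2-methoxy-4-vinylphenol (4-vinylguaiacol) | C=Cc1ccc(O)c(OC)c1 | starting material
2 | 1-benzyloxy-2-methoxy-4-vinylbenzene | C=Cc1ccc(OCc2ccccc2)c(OC)c1 | intermediate
3 | tetravinylstannane | C=C[Sn](C=C)(C=C)C=C | starting material
4 | vinyllithium | [Li]C=C | intermediate
5 | 3-(3,4-dihydroxyphenyl)propanoic acid (dihydrocaffeic acid) | OC(=O)CCc1ccc(O)c(O)c1 | starting material
6 | benzyl 3-[3,4-bis(benzyloxy)phenyl]propanoate | O=C(CCc1ccc(OCc2ccccc2)c(OCc2ccccc2)c1)OCc1ccccc1 | intermediate
7 | 3-[3,4-bis(benzyloxy)phenyl]propanoic acid | OC(=O)CCc1ccc(OCc2ccccc2)c(OCc2ccccc2)c1 | intermediate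
8 | 3-[3,4-bis(benzyloxy)phenyl]propanoyl chloride | O=C(Cl)CCc1ccc(OCc2ccccc2)c(OCc2ccccc2)c1 | intermediate
9 | 9-borabicyclo[3.3.1]nonane (9-BBN) | B1C2CCCC1CCC2 | starting material
10 | 9-[2-(4-benzyloxy-3-methoxyphenyl)ethyl]-9-borabicyclo[3.3.1]nonane | COc1cc(CCB2C3CCCC2CCC3)ccc1OCc1ccccc1 | intermediate
11 | lithium 9-[2-(4-benzyloxy-3-methoxyphenyl)ethyl]-9-vinyl-9-boratabicyclo[3.3.1]nonane (ate complex) | [Li+].C=C[B-]1(CCc2ccc(OCc3ccccc3)c(OC)c2)C2CCCC1CCC2 | intermediate
12 | (5R)-1-[3,4-bis(benzyloxy)phenyl]-7-(4-benzyloxy-3-methoxyphenyl)-5-(9-borabicyclo[3.3.1]nonan-9-yl)heptan-3-one | COc1cc(CC[C@@H](B2C3CCCC2CCC3)CC(=O)CCc2ccc(OCc3ccccc3)c(OCc3ccccc3)c2)ccc1OCc1ccccc1 | intermediate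
13 | (5R)-1-[3,4-bis(benzyloxy)phenyl]-7-(4-benzyloxy-3-methoxyphenyl)-5-hydroxyheptan-3-one | COc1cc(CC[C@@H](O)CC(=O)CCc2ccc(OCc3ccccc3)c(OCc3ccccc3)c2)ccc1OCc1ccccc1 | intermediate
14 | (5R)-1-(3,4-dihydroxyphenyl)-5-hydroxy-7-(4-hydroxy-3-methoxyphenyl)heptan-3-one | COc1cc(CC[C@@H](O)CC(=O)CCc2ccc(O)c(O)c2)ccc1O | target

Total step count: 6 (steps 3 and 5 are telescoped sequences).
Longest linear sequence: 4 steps (5 → 7 → 8 → 13 → 14; steps 3, 4, 5 and 6).

Steps most likely to fail

1. Step 5 (proposed new method). What may go wrong: insufficient facial discrimination by the diamine–nickel catalyst, erosion of enantiopurity by an uncatalysed racemic acylation-triggered shift of the borate, or gradual N-acylation of the secondary diamine by the acid chloride that leaves ligand-free nickel. The fallback uses known reactions only, sets out from borate 11 and acid chloride 8, and returns at 13. The established ligand-free racemic nickel-catalysed conjunctive acylation (NiBr2(dme), THF, 0 °C to rt) should give racemic 1-[3,4-bis(benzyloxy)phenyl]-7-(4-benzyloxy-3-methoxyphenyl)-5-(9-borabicyclo[3.3.1]nonan-9-yl)heptan-3-one F1. This is oxidised in the same flask (H2O2, pH 7 buffer) to the racemic 5-hydroxy ketone F2. Acid-catalysed dehydration (TsOH·H2O cat., toluene, 60 °C) removes the stereocentre and should give (E)-1-[3,4-bis(benzyloxy)phenyl]-7-(4-benzyloxy-3-methoxyphenyl)hept-4-en-3-one F3. Copper-catalysed enantioselective conjugate borylation of this acyclic enone (CuCl, NaOt-Bu, a Josiphos-type ferrocenyl diphosphine, B2pin2, MeOH, THF, rt) should then install boron at C5 as the (5R)-5-(pinacolboryl) ketone F4. The ligand enantiomer is chosen by a pilot run. Oxidation with NaBO3 in THF/water proceeds with retention and rejoins the route at 13.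

2. Step 4. What may go wrong: hydrolysis or intramolecular Friedel–Crafts acylation of the electron-rich ring while the acid chloride is made and stored, and carry-over of HCl that protonates the borate in step 5. The fallback sets out from acid 7 and returns at 13. Dehydrative coupling of two molecules of 7 with DCC (0.5 equiv, CH2Cl2, filtration of the urea) should give the symmetric 3-[3,4-bis(benzyloxy)phenyl]propanoic anhydride F5. This is a neutral, chloride-free acyl donor of a class already established in nickel-catalysed conjunctive acylation of 9-BBN borates. It replaces 8 in step 5 with the same catalyst, and the carboxylate leaving group is recovered as 7.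

3. Step 6. What may go wrong: acid-promoted dehydration of the aldol on the catalyst surface followed by saturation of the resulting enone, or stalling before the last benzyl ether is cleaved. The fallback sets out from 13 and arrives directly at 14. It is a non-reductive Lewis acid debenzylation with BCl3 and pentamethylbenzene as benzyl cation scavenger (CH2Cl2, −78 °C, cold MeOH quench). This cleaves aryl benzyl ethers without hydrogen or a metal surface and should spare the aryl methyl ether at that temperature. No new compound is made on the way (F0).

Further compounds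
F1 | step 5 | racemic 1-[3,4-bis(benzyloxy)phenyl]-7-(4-benzyloxy-3-methoxyphenyl)-5-(9-borabicyclo[3.3.1]nonan-9-yl)heptan-3-one | COc1cc(CCC(B2C3CCCC2CCC3)CC(=O)CCc2ccc(OCc3ccccc3)c(OCc3ccccc3)c2)ccc1OCc1ccccc1
F2 | step 5 | racemic 1-[3,4-bis(benzyloxy)phenyl]-7-(4-benzyloxy-3-methoxyphenyl)-5-hydroxyheptan-3-one | COc1cc(CCC(O)CC(=O)CCc2ccc(OCc3ccccc3)c(OCc3ccccc3)c2)ccc1OCc1ccccc1
F3 | step 5 | (E)-1-[3,4-bis(benzyloxy)phenyl]-7-(4-benzyloxy-3-methoxyphenyl)hept-4-en-3-one | COc1cc(CC/C=C/C(=O)CCc2ccc(OCc3ccccc3)c(OCc3ccccc3)c2)ccc1OCc1ccccc1
F4 | step 5 | (5R)-1-[3,4-bis(benzyloxy)phenyl]-7-(4-benzyloxy-3-methoxyphenyl)-5-(4,4,5,5-tetramethyl-1,3,2-dioxaborolan-2-yl)heptan-3-one | COc1cc(CC[C@@H](B2OC(C)(C)C(C)(C)O2)CC(=O)CCc2ccc(OCc3ccccc3)c(OCc3ccccc3)c2)ccc1OCc1ccccc1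
F5 | step 4 | 3-[3,4-bis(benzyloxy)phenyl]propanoic anhydride | O=C(CCc1ccc(OCc2ccccc2)c(OCc2ccccc2)c1)OC(=O)CCc1ccc(OCc2ccccc2)c(OCc2ccccc2)c1
F0 | step 6 | none | none
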